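The route rests on cutting ring C of the 5-hydroxy-7-methoxyflavonol half (unit 1) at O1–C8a, C4–C4a and O1–C2. The feature exploited is that ring A of unit 1 holds O1 (on C8a) and the C4 carbonyl (on C4a) on adjacent carbons, with the C5 oxygen beside C4a: the imprint an oxygen nucleophile and a migrating acyl group leave on 3,5-dimethoxybenzyne. One fluoride-triggered operation inserts this aryne into the acid C–O bond of an arylpropiolic acid and closes the pyranone by oxa-Michael addition. The acid already carries the diaryl ether and the benzyl-protected flavonol of unit 2, built by SNAr, chalcone oxidation and coupling with propiolic acid.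

Key step: step 10

Remark: the target has no stereocentre, so the only stereochemical elements are the E double bond of chalcone 7 and the racemic trans relationship in transient 8; 2',4',6'-trihydroxyacetophenone is used in anhydrous form.

Step 1
Reactants: 1 2-(benzyloxy)phenol
Product: 2 2-(benzyloxy)-4-iodophenol
Conditions: NIS, p-TsOH (cat.), MeCN, 0 °C → rt
Reagents that add atoms: N-iodosuccinimide, O=C1CCC(=O)N1I
Why: Electrophilic aromatic iodination in a polar solvent should go para to the free hydroxyl, the strongest donor on the ring, and leave the benzyl ether untouched.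

Step 2
Reactants: 2 2-(benzyloxy)-4-iodophenol; 3 4-fluoro-3-methoxybenzaldehyde
Product: 4 4-[2-(benzyloxy)-4-iodophenoxy]-3-methoxybenzaldehyde
Conditions: K2CO3, DMF, 120 °C
Reagents that add atoms: none
Why: Nucleophilic aromatic substitution (SNAr), in which the para-formyl group activates the C–F carbon towards the phenoxide while the unactivated aryl iodide stays inert in the absence of a metal catalyst.

Step 3
Reactants: 5 2',4',6'-trihydroxyacetophenone
Product: 6 1-[2,4-bis(benzyloxy)-6-hydroxyphenyl]ethan-1-one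
Conditions: BnBr (2 equiv), K2CO3, DMF, rt
Reagents that add atoms: benzyl bromide, BrCc1ccccc1
Why: Williamson etherification takes the two non-chelated phenols, because the hydroxyl hydrogen-bonded to the acetyl carbonyl is the least nucleophilic and should stay free.

Step 4
Reactants: 4 4-[2-(benzyloxy)-4-iodophenoxy]-3-methoxybenzaldehyde; 6 1-[2,4-bis(benzyloxy)-6-hydroxyphenyl]ethan-1-one
Product: 7 (E)-1-[2,4-bis(benzyloxy)-6-hydroxyphenyl]-3-{4-[2-(benzyloxy)-4-iodophenoxy]-3-methoxyphenyl}prop-2-en-1-one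
Conditions: KOH (aq.), EtOH–THF, rt
Reagents that add atoms: none
Why: Claisen–Schmidt aldol condensation of the methyl ketone with a non-enolisable aldehyde, where dehydration gives the conjugated enone in its thermodynamically preferred E geometry.

Step 5
Reactants: 7 (E)-1-[2,4-bis(benzyloxy)-6-hydroxyphenyl]-3-{4-[2-(benzyloxy)-4-iodophenoxy]-3-methoxyphenyl}prop-2-en-1-one
Product: 9 5,7-bis(benzyloxy)-2-{4-[2-(benzyloxy)-4-iodophenoxy]-3-methoxyphenyl}-3-hydroxy-4H-chromen-4-one, via racemic trans-dihydroflavonol 8 (not isolated)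
Conditions: H2O2 (30% aq.), NaOH (aq.), MeOH–THF, 0 °C → rt
Reagents that add atoms: hydrogen peroxide, OO
Why: Algar–Flynn–Oyamada oxidation, in which alkaline peroxide oxidises the enone, the 2'-phenoxide closes the pyranone to the trans-dihydroflavonol (racemic, both centres erased at once) and further oxidant dehydrogenates it to the flavonol, conditions to which the aryl iodide, benzyl ethers and diaryl ether are inert.

Step 6
Reactants: 9 5,7-bis(benzyloxy)-2-{4-[2-(benzyloxy)-4-iodophenoxy]-3-methoxyphenyl}-3-hydroxy-4H-chromen-4-one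
Product: 10 3,5,7-tris(benzyloxy)-2-{4-[2-(benzyloxy)-4-iodophenoxy]-3-methoxyphenyl}-4H-chromen-4-one
Conditions: BnBr, K2CO3, DMF, 50 °C
Reagents that add atoms: benzyl bromide, BrCc1ccccc1
Why: Williamson O-alkylation of the acidic enolic 3-hydroxyl, the only free hydroxyl left in the molecule.

Step 7
Reactants: 10 3,5,7-tris(benzyloxy)-2-{4-[2-(benzyloxy)-4-iodophenoxy]-3-methoxyphenyl}-4H-chromen-4-one; 11 propiolic acid (prop-2-ynoic acid)
Product: 12 3-{3-(benzyloxy)-4-[2-methoxy-4-(3,5,7-tris(benzyloxy)-4-oxo-4H-chromen-2-yl)phenoxy]phenyl}prop-2-ynoic acid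
Conditions: Pd(PPh3)4 (cat.), DBU, DMSO–THF, 30 °C; then dil. HCl
Reagents that add atoms: none
Why: Copper-free Sonogashira coupling of an aryl iodide with propiolic acid, where the low temperature and the absence of copper salts should keep the arylpropiolic acid from decarboxylating.

Step 8
Reactants: 13 3,5-dimethoxyphenol
Product: 14 2-bromo-3,5-dimethoxyphenol
Conditions: NBS, CH2Cl2, −78 °C → rt
Reagents that add atoms: N-bromosuccinimide, O=C1CCC(=O)N1Br
Why: Electrophilic aromatic bromination in a non-polar solvent at low temperature should take one of the two equivalent positions ortho to the hydroxyl (C2), which are less hindered than C4 between the two methoxy groups, and any 4-bromo isomer is removed by chromatography.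

Step 9
Reactants: 14 2-bromo-3,5-dimethoxyphenol
Product: 17 3,5-dimethoxy-2-(trimethylsilyl)phenyl trifluoromethanesulfonate, via aryl trimethylsilyl ether 15 (not isolated), via lithium 2-silylphenoxide 16 (not isolated)
Conditions: (Me3Si)2NH, THF, reflux, then evaporate; n-BuLi, THF, −100 °C; Tf2O, −100 °C → rt
Reagents that add atoms: hexamethyldisilazane, C[Si](C)(C)N[Si](C)(C)C; trifluoromethanesulfonic anhydride, O=S(=O)(OS(=O)(=O)C(F)(F)F)C(F)(F)F
Why: O-silylation followed by bromine–lithium exchange triggers a 1,3 O-to-C silyl shift (retro-Brook rearrangement), and the lithium phenoxide so released is triflated, the standard entry to ortho-silylaryl triflates.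

Step 10
Reactants: 12 3-{3-(benzyloxy)-4-[2-methoxy-4-(3,5,7-tris(benzyloxy)-4-oxo-4H-chromen-2-yl)phenoxy]phenyl}prop-2-ynoic acid; 17 3,5-dimethoxy-2-(trimethylsilyl)phenyl trifluoromethanesulfonate
Product: 20 2-{3-(benzyloxy)-4-[2-methoxy-4-(3,5,7-tris(benzyloxy)-4-oxo-4H-chromen-2-yl)phenoxy]phenyl}-5,7-dimethoxy-4H-chromen-4-one, via 3,5-dimethoxybenzyne 18 (not isolated), via cesium ortho-acylphenoxide 19 (not isolated)
Conditions: CsF, THF, 125 °C (sealed tube)
Reagents that add atoms: none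
Why: CsF removes the trimethylsilyl group and triflate departs to give aryne 18; the carboxylate of 12 then bonds through oxygen to the aryne carbon that has a CH neighbour, and the resulting aryl anion, sitting ortho to a methoxy group, adds to its own ester carbonyl (four-membered transition state, an anionic Fries-type 1,3-acyl shift) to give the ortho-acyl phenoxide 19. This phenoxide adds to the ynone in a 6-endo-dig oxa-Michael closure, and protonation at C3 completes ring C of unit 1. The closest known reaction type is the insertion of arynes into the C–O bond of carboxylic acids, which with arylpropiolic acids gives flavones directly. No stereocentre is formed. The step needs regiocontrol on the aryne and acyl transfer in preference to protonation of the aryl anion: the methoxy group next to the triple bond stabilises the neighbouring carbanion inductively and so sends the oxygen to the far carbon (C8a), which puts the acyl carbon on C4a beside the C5 oxygen, while the aprotic medium and the high temperature favour the intramolecular acyl shift. The benzyl ethers, the diaryl ether and the finished chromone of unit 2 offer the aryne neither a nucleophile nor an acidic site.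

Step 11
Reactants: 20 2-{3-(benzyloxy)-4-[2-methoxy-4-(3,5,7-tris(benzyloxy)-4-oxo-4H-chromen-2-yl)phenoxy]phenyl}-5,7-dimethoxy-4H-chromen-4-one
Product: 23 2-{3-(benzyloxy)-4-[2-methoxy-4-(3,5,7-tris(benzyloxy)-4-oxo-4H-chromen-2-yl)phenoxy]phenyl}-3-hydroxy-5,7-dimethoxy-4H-chromen-4-one, via 3-lithioflavone 21 (not isolated), via lithium trimethoxyborate 22 (not isolated)
Conditions: LiN(iPr)2, THF, −78 °C; B(OMe)3, −78 → 0 °C; H2O2 (30% aq.), AcOH, 0 °C → rt
Reagents that add atoms: hydrogen peroxide, OO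
Why: Deprotonation–borylation–oxidation, in which the amide base removes the only acidic C–H (C3 of the new flavone, next to the carbonyl), the vinyl-lithium is borylated and peroxide converts C–B into C–O, while the other chromone has no C3–H and aryl benzyl ethers are not metalated by this base at −78 °C.

Step 12
Reactants: 23 2-{3-(benzyloxy)-4-[2-methoxy-4-(3,5,7-tris(benzyloxy)-4-oxo-4H-chromen-2-yl)phenoxy]phenyl}-3-hydroxy-5,7-dimethoxy-4H-chromen-4-one
Product: 24 3,5-dihydroxy-2-{3-hydroxy-4-[2-methoxy-4-(3,5,7-trihydroxy-4-oxo-4H-chromen-2-yl)phenoxy]phenyl}-7-methoxy-4H-chromen-4-one (target, CNP0190193.0)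
Conditions: BCl3, C6HMe5, CH2Cl2, −78 °C → rt; then H2O
Reagents that add atoms: none
Why: Lewis-acid ether cleavage, in which BCl3 removes the four benzyl groups at low temperature with pentamethylbenzene trapping the benzyl cations (Friedel–Crafts) and on warming cleaves only the C5 methyl ether, whose oxygen sits in a six-membered boron chelate with the C4 carbonyl, so the C7 and C3' methyl ethers should survive.

Compound list
1 | 2-(benzyloxy)phenol | Oc1ccccc1OCc1ccccc1 | starting material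
2 | 2-(benzyloxy)-4-iodophenol | Oc1ccc(I)cc1OCc1ccccc1 | intermediate
3 | 4-fluoro-3-methoxybenzaldehyde | COc1cc(C=O)ccc1F | starting material
4 | 4-[2-(benzyloxy)-4-iodophenoxy]-3-methoxybenzaldehyde | COc1cc(C=O)ccc1Oc1ccc(I)cc1OCc1ccccc1 | intermediate
5 | 2',4',6'-trihydroxyacetophenone | CC(=O)c1c(O)cc(O)cc1O | starting material
6 | 1-[2,4-bis(benzyloxy)-6-hydroxyphenyl]ethan-1-one | CC(=O)c1c(O)cc(OCc2ccccc2)cc1OCc1ccccc1 | intermediate
7 | (E)-1-[2,4-bis(benzyloxy)-6-hydroxyphenyl]-3-{4-[2-(benzyloxy)-4-iodophenoxy]-3-methoxyphenyl}prop-2-en-1-one | COc1cc(/C=C/C(=O)c2c(O)cc(OCc3ccccc3)cc2OCc2ccccc2)ccc1Oc1ccc(I)cc1OCc1ccccc1 | intermediate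
8 | racemic trans-5,7-bis(benzyloxy)-2-{4-[2-(benzyloxy)-4-iodophenoxy]-3-methoxyphenyl}-3-hydroxychroman-4-one, (2R,3R) enantiomer drawn | COc1cc([C@H]2Oc3cc(OCc4ccccc4)cc(OCc4ccccc4)c3C(=O)[C@@H]2O)ccc1Oc1ccc(I)cc1OCc1ccccc1 | intermediate
9 | 5,7-bis(benzyloxy)-2-{4-[2-(benzyloxy)-4-iodophenoxy]-3-methoxyphenyl}-3-hydroxy-4H-chromen-4-one | COc1cc(-c2oc3cc(OCc4ccccc4)cc(OCc4ccccc4)c3c(=O)c2O)ccc1Oc1ccc(I)cc1OCc1ccccc1 | intermediate
10 | 3,5,7-tris(benzyloxy)-2-{4-[2-(benzyloxy)-4-iodophenoxy]-3-methoxyphenyl}-4H-chromen-4-one | COc1cc(-c2oc3cc(OCc4ccccc4)cc(OCc4ccccc4)c3c(=O)c2OCc2ccccc2)ccc1Oc1ccc(I)cc1OCc1ccccc1 | intermediate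
11 | propiolic acid (prop-2-ynoic acid) | C#CC(=O)O | starting material
12 | 3-{3-(benzyloxy)-4-[2-methoxy-4-(3,5,7-tris(benzyloxy)-4-oxo-4H-chromen-2-yl)phenoxy]phenyl}prop-2-ynoic acid | OC(=O)C#Cc1ccc(Oc2ccc(-c3oc4cc(OCc5ccccc5)cc(OCc5ccccc5)c4c(=O)c3OCc3ccccc3)cc2OC)c(OCc2ccccc2)c1 | intermediate
13 | 3,5-dimethoxyphenol | COc1cc(O)cc(OC)c1 | starting material
14 | 2-bromo-3,5-dimethoxyphenol | COc1cc(O)c(Br)c(OC)c1 | intermediate
15 | (2-bromo-3,5-dimethoxyphenoxy)trimethylsilane | COc1cc(O[Si](C)(C)C)c(Br)c(OC)c1 | intermediate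
16 | lithium 3,5-dimethoxy-2-(trimethylsilyl)phenoxide | COc1cc([O-])c([Si](C)(C)C)c(OC)c1.[Li+] | intermediate
17 | 3,5-dimethoxy-2-(trimethylsilyl)phenyl trifluoromethanesulfonate | COc1cc(OC)c([Si](C)(C)C)c(OS(=O)(=O)C(F)(F)F)c1 | intermediate
18 | 3,5-dimethoxybenzyne (1,2-didehydro-3,5-dimethoxybenzene) | COC1=CC(OC)=CC#C1 | intermediate
19 | cesium 3,5-dimethoxy-2-(3-arylprop-2-ynoyl)phenoxide, aryl being the 3-(benzyloxy)-4-aryloxyphenyl group of 12 with protected unit 2 | COc1cc([O-])c(C(=O)C#Cc2ccc(Oc3ccc(-c4oc5cc(OCc6ccccc6)cc(OCc6ccccc6)c5c(=O)c4OCc4ccccc4)cc3OC)c(OCc3ccccc3)c2)c(OC)c1.[Cs+] | intermediate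
20 | 2-{3-(benzyloxy)-4-[2-methoxy-4-(3,5,7-tris(benzyloxy)-4-oxo-4H-chromen-2-yl)phenoxy]phenyl}-5,7-dimethoxy-4H-chromen-4-one | COc1cc(OC)c2c(=O)cc(-c3ccc(Oc4ccc(-c5oc6cc(OCc7ccccc7)cc(OCc7ccccc7)c6c(=O)c5OCc5ccccc5)cc4OC)c(OCc4ccccc4)c3)oc2c1 | intermediate
21 | 3-lithio derivative of 20 (lithium on C3 of the 5,7-dimethoxychromone) | [Li]c1c(-c2ccc(Oc3ccc(-c4oc5cc(OCc6ccccc6)cc(OCc6ccccc6)c5c(=O)c4OCc4ccccc4)cc3OC)c(OCc3ccccc3)c2)oc2cc(OC)cc(OC)c2c1=O | intermediate
22 | lithium trimethoxyborate of 20 (B(OMe)3 unit on C3 of the 5,7-dimethoxychromone) | CO[B-](OC)(OC)c1c(-c2ccc(Oc3ccc(-c4oc5cc(OCc6ccccc6)cc(OCc6ccccc6)c5c(=O)c4OCc4ccccc4)cc3OC)c(OCc3ccccc3)c2)oc2cc(OC)cc(OC)c2c1=O.[Li+] | intermediate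
23 | 2-{3-(benzyloxy)-4-[2-methoxy-4-(3,5,7-tris(benzyloxy)-4-oxo-4H-chromen-2-yl)phenoxy]phenyl}-3-hydroxy-5,7-dimethoxy-4H-chromen-4-one | COc1cc(OC)c2c(=O)c(O)c(-c3ccc(Oc4ccc(-c5oc6cc(OCc7ccccc7)cc(OCc7ccccc7)c6c(=O)c5OCc5ccccc5)cc4OC)c(OCc4ccccc4)c3)oc2c1 | intermediate
24 | 3,5-dihydroxy-2-{3-hydroxy-4-[2-methoxy-4-(3,5,7-trihydroxy-4-oxo-4H-chromen-2-yl)phenoxy]phenyl}-7-methoxy-4H-chromen-4-one | COc1cc(O)c2c(=O)c(O)c(-c3ccc(Oc4ccc(-c5oc6cc(O)cc(O)c6c(=O)c5O)cc4OC)c(O)c3)oc2c1 | target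

Total step count: 12. Longest linear sequence: 9 steps (steps 1, 2, 4, 5, 6, 7, 10, 11 and 12, from 2-(benzyloxy)phenol 1).

Steps most likely to fail

Step 10. The aryl anion may be protonated before the acyl group migrates, which stops the sequence at the aryl ester stage, and the propiolic acid may lose CO2 at 125 °C. The fallback closes ring C of unit 1 by carbonylative annulation; it sets out from acid 12 and phenol 13 and comes back at flavone 20. Protodecarboxylation of 12 (CuCl cat., Et3N, MeCN, 60 °C) should give the terminal alkyne F1. Iodination of 13 ortho to the hydroxyl (NIS, CH2Cl2, 0 °C) should give 2-iodo-3,5-dimethoxyphenol F2. Carbonylative Sonogashira coupling of F1 with F2 (PdCl2(PPh3)2 cat., CO, Et2NH, 120 °C) passes through the ortho-hydroxyaryl ynone F3, which the amine is expected to close 6-endo to 20.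

Step 5. With the 6'-benzyloxy group present, the phenoxide may close onto the alpha carbon of the oxidised enone (five-membered ring) instead of the beta carbon. The fallback separates ring closure from C3 oxygenation; it sets out from chalcone 7 and comes back at flavonol 9. Oxidative cyclisation with catalytic I2 in DMSO at 120 °C should give the flavone F4. Deprotonation at C3 with LiN(iPr)2 (THF, −78 °C, one equivalent so that the ring C–H next to iodine is not touched) gives the 3-lithioflavone F5, B(OMe)3 turns it into the lithium trimethoxyborate F6, and H2O2/AcOH oxidises the C–B bond to give 9.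

Step 11. Metalation of the large, poorly soluble substrate may stay incomplete at −78 °C, or the base or the lithiated flavone may attack the second chromone. The fallback carries both halves as flavones and introduces both C3 oxygens together by epoxidation, which is clean only when neither half is yet an enol ether. It sets out from chalcone 7 and comes back at target 24.
- Cyclisation of 7 (I2 cat., DMSO, 120 °C) gives the flavone F4.
- Coupling with 11 under the conditions of step 7 should give the flavone-bearing arylpropiolic acid F7.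
- Annulation with 17 under the conditions of step 10, through aryne 18 and the cesium ortho-acylphenoxide F8, should give the bis-flavone F9.
- Dimethyldioxirane (acetone–CH2Cl2, 0 °C) should epoxidise both C2=C3 bonds to the bis-epoxide F10 (mixture of diastereomers), and p-TsOH opens both epoxides to the bis-flavonol F11.
- BCl3/C6HMe5 as in step 12 removes the three benzyl groups and the C5 methyl group to give 24.

Further compounds
F1 | step 10 | 3,5,7-tris(benzyloxy)-2-{4-[2-(benzyloxy)-4-ethynylphenoxy]-3-methoxyphenyl}-4H-chromen-4-one | C#Cc1ccc(Oc2ccc(-c3oc4cc(OCc5ccccc5)cc(OCc5ccccc5)c4c(=O)c3OCc3ccccc3)cc2OC)c(OCc2ccccc2)c1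
F2 | step 10 | 2-iodo-3,5-dimethoxyphenol | COc1cc(O)c(I)c(OC)c1
F3 | step 10 | 1-(2-hydroxy-4,6-dimethoxyphenyl)-3-arylprop-2-yn-1-one, aryl as in 12 | COc1cc(O)c(C(=O)C#Cc2ccc(Oc3ccc(-c4oc5cc(OCc6ccccc6)cc(OCc6ccccc6)c5c(=O)c4OCc4ccccc4)cc3OC)c(OCc3ccccc3)c2)c(OC)c1
F4 | step 5 | 5,7-bis(benzyloxy)-2-{4-[2-(benzyloxy)-4-iodophenoxy]-3-methoxyphenyl}-4H-chromen-4-one | COc1cc(-c2cc(=O)c3c(OCc4ccccc4)cc(OCc4ccccc4)cc3o2)ccc1Oc1ccc(I)cc1OCc1ccccc1
F5 | step 5 | 3-lithio derivative of F4 | COc1cc(-c2oc3cc(OCc4ccccc4)cc(OCc4ccccc4)c3c(=O)c2[Li])ccc1Oc1ccc(I)cc1OCc1ccccc1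
F6 | step 5 | lithium trimethoxyborate of F4 (boron on C3) | COc1cc(-c2oc3cc(OCc4ccccc4)cc(OCc4ccccc4)c3c(=O)c2[B-](OC)(OC)OC)ccc1Oc1ccc(I)cc1OCc1ccccc1.[Li+]
F7 | step 11 | 3-{3-(benzyloxy)-4-[4-(5,7-bis(benzyloxy)-4-oxo-4H-chromen-2-yl)-2-methoxyphenoxy]phenyl}prop-2-ynoic acid | OC(=O)C#Cc1ccc(Oc2ccc(-c3cc(=O)c4c(OCc5ccccc5)cc(OCc5ccccc5)cc4o3)cc2OC)c(OCc2ccccc2)c1
F8 | step 11 | cesium 3,5-dimethoxy-2-(3-arylprop-2-ynoyl)phenoxide, aryl as in F7 | COc1cc([O-])c(C(=O)C#Cc2ccc(Oc3ccc(-c4cc(=O)c5c(OCc6ccccc6)cc(OCc6ccccc6)cc5o4)cc3OC)c(OCc3ccccc3)c2)c(OC)c1.[Cs+]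
F9 | step 11 | 2-{3-(benzyloxy)-4-[4-(5,7-bis(benzyloxy)-4-oxo-4H-chromen-2-yl)-2-methoxyphenoxy]phenyl}-5,7-dimethoxy-4H-chromen-4-one | COc1cc(OC)c2c(=O)cc(-c3ccc(Oc4ccc(-c5cc(=O)c6c(OCc7ccccc7)cc(OCc7ccccc7)cc6o5)cc4OC)c(OCc4ccccc4)c3)oc2c1
F10 | step 11 | 2,3:2,3-bis-epoxide of F9 (both chromone C2=C3 bonds epoxidised, mixture of diastereomers, one drawn) | COc1cc(OC)c2c(c1)O[C@@]1(c3ccc(Oc4ccc([C@@]56Oc7cc(OCc8ccccc8)cc(OCc8ccccc8)c7C(=O)[C@@H]5O6)cc4OC)c(OCc4ccccc4)c3)O[C@H]1C2=O
F11 | step 11 | 2-{3-(benzyloxy)-4-[4-(5,7-bis(benzyloxy)-3-hydroxy-4-oxo-4H-chromen-2-yl)-2-methoxyphenoxy]phenyl}-3-hydroxy-5,7-dimethoxy-4H-chromen-4-one | COc1cc(OC)c2c(=O)c(O)c(-c3ccc(Oc4ccc(-c5oc6cc(OCc7ccccc7)cc(OCc7ccccc7)c6c(=O)c5O)cc4OC)c(OCc4ccccc4)c3)oc2c1
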